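The gamma run held a quarter of the reagent of the theta run and the eta run twice the solid substrate of either, yet by 20.0 h they had lost much the same amount of it: 1.70 mM, 1.94 mM and 1.73 mM.

| flask | solid substrate | reagent | remark | time |
|---|---|---|---|---|
| gamma | 17 mM | 11 mM | run made earlier |  |
| theta | 17 mM | 44 mM | run made earlier |  |
| eta | 34 mM | 22.1 mM | run made earlier |  |
| flask | 17 mM | 22.1 mM |  | 25 h |

| run | time / h | solid substrate / % | first product / % | bis adduct / % |
|---|---|---|---|---|
| gamma | 1.50 | 99.6 | 0.3 | 0.5 |
| gamma | 4.00 | 98.7 | 0 | 0.4 |
| gamma | 8.00 | 95.1 | 0.1 | 1.0 |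
| gamma | 20.0 | 90.0 | 2.7 | 1.0 |
| theta | 2.50 | 99.3 | 0 | 0 |
| theta | 8.00 | 95.3 | 1.7 | 0 |
| theta | 12.0 | 92.9 | 3.4 | 1.0 |
| theta | 20.0 | 88.6 | 3.9 | 0.3 |
| eta | 5.00 | 96.9 | 0.6 | 0 |
| eta | 10.0 | 97.9 | 0 | 0.4 |
| eta | 15.0 | 96.0 | 1.3 | 0 |
| eta | 20.0 | 94.9 | 1.9 | 0 |

(each reading ± 0.5 percentage points)

- given per volume of solution although it is solid: solid substrate
- at the start none of the solid substrate is in solution

* solid substrate at 25 h, in percent of the solid substrate charged (only what is still solid)
* first product at 25 h, in percent of the solid substrate charged
* bis adduct at 25 h, in percent of the solid substrate charged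
* tris adduct at 25 h, in percent of the solid substrate charged

So count the solid in mM, not in percent. Divide the mean of those losses by the time and you have the wear rate, the solid lost per hour averaged over the curve: 0.0895 mM h⁻¹. As far as these readings go, the loss looks zero-order in solid. The flask has the solid charge of gamma and theta, with reagent between theirs. Over 25 h it should therefore lose 2.24 mM of its 17 mM, which leaves 86.8% solid.

The weak link is the straight line, since a mean can hide a slowing. So take the later stretch, from 8.00 h to 20.0 h, in gamma and theta. It gives 0.0836 mM h⁻¹, a little lower than the wear rate. Run that rate on from their mean at 20.0 h, 89.3%, and you reach 86.8%. This comes from the same readings, so it is no independent check, but the slowing they show leaves the estimate where it stood.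

The forecast gives 4.5% first product, 0.9% bis adduct, 0.2% tris adduct and 87% solid substrate, the last on the ground that “dissolution looks roughly zero-order”.

The flask gives 87.4% solid substrate, 4.35% first product, 1.28% bis adduct and 1.53% tris adduct.

    reagent + bis adduct ⇌ tris adduct (K = 140 L mol⁻¹, k = 9.50 L mol⁻¹ h⁻¹)
    reagent + first product → bis adduct (k = 2.51 L mol⁻¹ h⁻¹)
    starting material + reagent → first product (k = 4.34 L mol⁻¹ h⁻¹)
    solid substrate ⇌ starting material, rate k4*(cs4 - [starting material]) while solid is left; crystals form when [starting material] > cs4 (solubility = 2.50 mM, k = 0.0443 h⁻¹)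
    starting material + first product → side product (k = 13.3 L mol⁻¹ h⁻¹)

The flask's solid went at 0.0856 mM h⁻¹ on the mean, just under the wear rate read off the runs. At 25.0 h the dissolved starting material in the flask stands at 0.758 mM, lower than its solubility of 2.5 mM. Take the same charges left until 2.5 d: the wear rate leaves 68.4% solid, and that flask holds 72.0%.

The data were computed with constants of no real substance, noise included.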